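## Retrosynthetic overview

1. The target comes from flavanone 20 by C4 deoxygenation and desilylation. Its C8 prenyl group is delivered from a 5-O-prenyl ether by a Claisen–Cope relay, and its C7 oxygen by C–H borylation/oxidation of 5-hydroxyflavanone 10.
2. Flavanone 10 comes from dione 8 by dehydrogenation of ring A, which is carried as a cyclohexenone until then.
3. Dione 8 is cut at C2–C3 and C8a–O1 into enol silane 3 (from 2-acetyl-3-methoxycyclohexenone) and ring B aldehyde 5, joined by an asymmetric Mukaiyama aldol/addition–elimination sequence (formal hetero-Diels–Alder reaction).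
4. Feature: O1–C2–C3–C4 of ring C, with the C2 stereocentre, is an aldehyde C=O plus a two-carbon enolate, and C4a, C5 and C8a of ring A are the three carbons of a 2-acylcyclohexane-1,3-dione. O5 is therefore a carbonyl from the start and stays distinct from O7, which is added later.
5. Ring order: ring B bought as the arene, ring A bought as a non-aromatic carbocycle, ring C closed in step 4, ring A aromatised in step 5.

Key step: step 4

Remark: flavan numbering (O1, C2, C3, C4, C4a, C5–C8, C8a) is used for all bicyclic compounds; it is assumed that kinetic deprotonation of 2 takes place at the acetyl methyl group and not at C4 or C6 of the ring.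

## Route

Step 1
Reactants: 1 2-acetylcyclohexane-1,3-dione
Product: 2 2-acetyl-3-methoxycyclohex-2-en-1-one
Conditions: Me3SiCHN2, PhMe/MeOH (4:1), 0 °C to rt
Reagents that add atoms: (trimethylsilyl)diazomethane, C[Si](C)(C)C=[N+]=[N-]
Why: The enolised β-triketone is about as acidic as a carboxylic acid and should be O-methylated by the diazomethane equivalent on its predominant endocyclic enol, giving the ring vinylogous ester (diazoalkane O-methylation of an acidic enol).

Step 2
Reactants: 2 2-acetyl-3-methoxycyclohex-2-en-1-one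
Product: 3 3-methoxy-2-[1-(triethylsilyloxy)ethenyl]cyclohex-2-en-1-one
Conditions: LiN(SiMe3)2 (1.1 equiv), THF, −78 °C (2 added to the base); Et3SiCl, −78 to 0 °C; filtration through Et3N-deactivated silica
Reagents that add atoms: chlorotriethylsilane, CC[Si](Cl)(CC)CC
Why: Kinetic deprotonation by the hindered amide should take the unhindered acetyl methyl protons (the acetyl carbonyl, twisted out of conjugation by the flanking C1 carbonyl and C3 methoxy group, is the more ketone-like one), and the lithium enolate is trapped on oxygen (silyl enol ether formation).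

Step 3
Reactants: 4 3-hydroxy-5-methoxybenzaldehyde
Product: 5 3-methoxy-5-(triisopropylsilyloxy)benzaldehyde
Conditions: iPr3SiCl, imidazole, DMF, rt
Reagents that add atoms: chlorotriisopropylsilane, CC(C)[Si](Cl)(C(C)C)C(C)C
Why: Standard imidazole-mediated silylation of a phenol; the bulky aryl silyl ether should survive the Lewis acids, CF3CO2H, oxidants and hydride used later and fall only to fluoride in the last step.

Step 4
Reactants: 3 3-methoxy-2-[1-(triethylsilyloxy)ethenyl]cyclohex-2-en-1-one, 5 3-methoxy-5-(triisopropylsilyloxy)benzaldehyde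
Product: 8 (S)-2-[3-methoxy-5-(triisopropylsilyloxy)phenyl]-2,3,7,8-tetrahydro-4H-chromene-4,5(6H)-dione, via triethylsilyl aldol ether 6 (not isolated), via hydroxy ketone 7 (not isolated)
Conditions: (S)-BINOL (20 mol %), Ti(OiPr)4 (10 mol %), CF3CO2H (cat.), 4 Å molecular sieves, Et2O, −20 °C to rt, 3 in 1.3 equiv; then CF3CO2H, CH2Cl2, 0 °C
Reagents that add atoms: none
Why: The BINOL complex of tetravalent titanium binds the aldehyde, and the CH2 terminus of the enol silane (future C3) adds to the aldehyde carbon (future C2) through an open Mukaiyama aldol transition state, the silyl group moving to the aldolate oxygen to give 6; the closest known reaction is the titanium–BINOL-catalysed formal hetero-Diels–Alder reaction of 1-alkoxy-3-silyloxy dienes with aromatic aldehydes. CF3CO2H then cleaves the triethylsilyl ether, the free hydroxyl of 7 adds to the methoxy-bearing β-carbon of the ring vinylogous ester (future C8a) and methanol is expelled, a 6-endo-trig addition–elimination that closes ring C and turns the aldehyde oxygen into O1. The C2 stereocentre is set in the aldol event by the chiral ligand: (S)-BINOL is expected, by analogy with additions of allyl and enol silane nucleophiles to aromatic aldehydes under this catalyst, to direct attack to the Si face, which gives 2S; the sense is to be confirmed on 8 and (R)-BINOL used if it proves opposite. Regioselectivity follows from the polarity of the diene, since only the enol silane carbon is nucleophilic and only the methoxy-bearing carbon can undergo addition–elimination, and the acidic, base-free ring closure should leave the new C2–O1 bond intact.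

Step 5
Reactants: 8 (S)-2-[3-methoxy-5-(triisopropylsilyloxy)phenyl]-2,3,7,8-tetrahydro-4H-chromene-4,5(6H)-dione
Product: 10 (2S)-5-hydroxy-2-[3-methoxy-5-(triisopropylsilyloxy)phenyl]chroman-4-one, via silyl dienol ether 9 (not isolated)
Conditions: Me3SiOTf (1.2 equiv), Et3N (2 equiv), CH2Cl2, 0 °C; pentane, filtration, evaporation; DDQ (1.05 equiv), 2,4,6-collidine, PhMe, 0 °C to rt; 1 M HCl work-up
Reagents that add atoms: none
Why: Soft enolisation should remove a C8 proton, the only C–H of 8 that is vinylogous to both carbonyl groups (either ring A enol silane would serve), and DDQ then abstracts hydride from C7 of the dienol ether (quinone oxidation of a silyl enol ether), silicon is lost and the cyclohexadienone tautomerises to the phenol hydrogen-bonded to C4=O, while C2 is untouched because no base strong enough to open ring C by β-elimination is present.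

Step 6
Reactants: 10 (2S)-5-hydroxy-2-[3-methoxy-5-(triisopropylsilyloxy)phenyl]chroman-4-one
Product: 13 (2S)-5-hydroxy-2-[3-methoxy-5-(triisopropylsilyloxy)phenyl]-7-(4,4,5,5-tetramethyl-1,3,2-dioxaborolan-2-yl)chroman-4-one, via O-boryl ether 11 (not isolated), via O-boryl C7 boronate 12 (not isolated)
Conditions: pinacolborane (1.1 equiv), THF, rt to 40 °C; [Ir(OMe)(cod)]2 (1.5 mol %), 4,4'-di-tert-butyl-2,2'-bipyridine (3 mol %), B2pin2 (1.0 equiv), THF, 70 °C; MeOH, rt
Reagents that add atoms: bis(pinacolato)diboron, CC1(C)OB(OC1(C)C)B1OC(C)(C)C(C)(C)O1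
Why: Pinacolborane masks the phenol as its O-boryl ether (and is regenerated in the C–H step), and the sterically governed iridium-catalysed aromatic C–H borylation should take C7, the only aromatic C–H with two unsubstituted neighbours (C6 and C8 lie ortho to oxygen and every C–H of ring B is flanked by two substituents); methanol then frees the phenol.

Step 7
Reactants: 13 (2S)-5-hydroxy-2-[3-methoxy-5-(triisopropylsilyloxy)phenyl]-7-(4,4,5,5-tetramethyl-1,3,2-dioxaborolan-2-yl)chroman-4-one
Product: 14 (2S)-5,7-dihydroxy-2-[3-methoxy-5-(triisopropylsilyloxy)phenyl]chroman-4-one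
Conditions: Oxone (2KHSO5·KHSO4·K2SO4), acetone/H2O (1:1), 0 °C to rt, 15 min; aq. NaHSO3
Reagents that add atoms: potassium peroxymonosulfate (active salt of Oxone), [K+].[O-]S(=O)(=O)OO
Why: Peroxymonosulfate converts the aryl boronate into the phenol by boron-to-oxygen 1,2-aryl migration under slightly acidic conditions (oxidation of an aryl boronic ester), which avoids the basic peroxide that could open the flavanone ring.

Step 8
Reactants: 14 (2S)-5,7-dihydroxy-2-[3-methoxy-5-(triisopropylsilyloxy)phenyl]chroman-4-one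
Product: 15 (2S)-5-hydroxy-2-[3-methoxy-5-(triisopropylsilyloxy)phenyl]-7-(triisopropylsilyloxy)chroman-4-one
Conditions: iPr3SiCl (1.05 equiv), imidazole, CH2Cl2/DMF, 0 °C
Reagents that add atoms: chlorotriisopropylsilane, CC(C)[Si](Cl)(C(C)C)C(C)C
Why: The C5 hydroxyl is held in a hydrogen bond to C4=O and is far less nucleophilic than the C7 hydroxyl, so one equivalent of silyl chloride should silylate O7 only (selective phenol silylation).

Step 9
Reactants: 15 (2S)-5-hydroxy-2-[3-methoxy-5-(triisopropylsilyloxy)phenyl]-7-(triisopropylsilyloxy)chroman-4-one, 16 3-methylbut-2-en-1-ol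
Product: 17 (2S)-2-[3-methoxy-5-(triisopropylsilyloxy)phenyl]-5-(3-methylbut-2-enyloxy)-7-(triisopropylsilyloxy)chroman-4-one
Conditions: PPh3, DIAD, THF, 0 °C to rt
Reagents that add atoms: none
Why: Mitsunobu etherification alkylates the chelated C5 phenol with the primary allylic alcohol at its CH2 terminus under neutral conditions, so the base-sensitive flavanone ring is not opened.

Step 10
Reactants: 17 (2S)-2-[3-methoxy-5-(triisopropylsilyloxy)phenyl]-5-(3-methylbut-2-enyloxy)-7-(triisopropylsilyloxy)chroman-4-one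
Product: 20 (2S)-5-hydroxy-2-[3-methoxy-5-(triisopropylsilyloxy)phenyl]-8-(3-methylbut-2-enyl)-7-(triisopropylsilyloxy)chroman-4-one, via ortho-dienone 18 (not isolated), via para-dienone 19 (not isolated)
Conditions: Eu(fod)3 [tris(6,6,7,7,8,8,8-heptafluoro-2,2-dimethyloctane-3,5-dionato)europium] (10 mol %), CHCl3, 60 °C, sealed tube
Reagents that add atoms: none
Why: The europium chelate of C4=O and O5 accelerates the aromatic Claisen rearrangement to C6, and the 1,1-dimethylallyl group of dienone 18, crowded by the C7 silyloxy group, should move on to C8 by Cope rearrangement before it can tautomerise, after which enolisation of 19 restores the phenol (para-Claisen–Cope relay, two consecutive [3,3] shifts) with the prenyl group attached through its CH2.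

Step 11
Reactants: 20 (2S)-5-hydroxy-2-[3-methoxy-5-(triisopropylsilyloxy)phenyl]-8-(3-methylbut-2-enyl)-7-(triisopropylsilyloxy)chroman-4-one
Product: 23 (2S)-2-[3-methoxy-5-(triisopropylsilyloxy)phenyl]-8-(3-methylbut-2-enyl)-7-(triisopropylsilyloxy)chroman-5-ol, via ethyl carbonate 21 (not isolated), via ortho-quinone methide 22 (not isolated)
Conditions: ClCO2Et, Et3N, THF, 0 °C; then NaBH4, H2O, 0 °C to rt
Reagents that add atoms: none
Why: Ortho-hydroxyl-assisted deoxygenation of an aryl ketone: borohydride reduces C4=O, the carbonate moves to the new alkoxide and is expelled by the phenoxide to give ortho-quinone methide 22, and a second hydride adds at C4, leaving the C2 stereocentre, the prenyl alkene and both silyl ethers untouched.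

Step 12
Reactants: 23 (2S)-2-[3-methoxy-5-(triisopropylsilyloxy)phenyl]-8-(3-methylbut-2-enyl)-7-(triisopropylsilyloxy)chroman-5-ol
Product: 24 (2S)-2-(3-hydroxy-5-methoxyphenyl)-8-(3-methylbut-2-enyl)chromane-5,7-diol
Conditions: Bu4NF (2.5 equiv), AcOH (2.5 equiv), THF, 0 °C; aq. NH4Cl
Reagents that add atoms: none
Why: Fluoride cleaves both aryl triisopropylsilyl ethers (fluoride-mediated desilylation), and the acetic acid buffer protects the electron-rich triphenol and its acid- and base-sensitive prenyl/phenol array.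

## Compound list

1 | 2-acetylcyclohexane-1,3-dione | CC(=O)C1C(=O)CCCC1=O | starting material
2 | 2-acetyl-3-methoxycyclohex-2-en-1-one | COC1=C(C(C)=O)C(=O)CCC1 | intermediate
3 | 3-methoxy-2-[1-(triethylsilyloxy)ethenyl]cyclohex-2-en-1-one | C=C(O[Si](CC)(CC)CC)C1=C(OC)CCCC1=O | intermediate
4 | 3-hydroxy-5-methoxybenzaldehyde | COc1cc(O)cc(C=O)c1 | starting material
5 | 3-methoxy-5-(triisopropylsilyloxy)benzaldehyde | COc1cc(O[Si](C(C)C)(C(C)C)C(C)C)cc(C=O)c1 | intermediate
6 | 3-methoxy-2-[(3S)-3-[3-methoxy-5-(triisopropylsilyloxy)phenyl]-3-(triethylsilyloxy)propanoyl]cyclohex-2-en-1-one | COc1cc(O[Si](C(C)C)(C(C)C)C(C)C)cc([C@@H](O[Si](CC)(CC)CC)CC(=O)C2=C(OC)CCCC2=O)c1 | intermediate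
7 | 2-[(3S)-3-hydroxy-3-[3-methoxy-5-(triisopropylsilyloxy)phenyl]propanoyl]-3-methoxycyclohex-2-en-1-one | COc1cc(O[Si](C(C)C)(C(C)C)C(C)C)cc([C@@H](O)CC(=O)C2=C(OC)CCCC2=O)c1 | intermediate
8 | (S)-2-[3-methoxy-5-(triisopropylsilyloxy)phenyl]-2,3,7,8-tetrahydro-4H-chromene-4,5(6H)-dione | COc1cc(O[Si](C(C)C)(C(C)C)C(C)C)cc([C@@H]2CC(=O)C3=C(CCCC3=O)O2)c1 | intermediate
9 | (2S)-2-[3-methoxy-5-(triisopropylsilyloxy)phenyl]-5-(trimethylsilyloxy)-2,3,6,7-tetrahydro-4H-chromen-4-one | COc1cc(O[Si](C(C)C)(C(C)C)C(C)C)cc([C@@H]2CC(=O)C3=C(O[Si](C)(C)C)CCC=C3O2)c1 | intermediate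
10 | (2S)-5-hydroxy-2-[3-methoxy-5-(triisopropylsilyloxy)phenyl]chroman-4-one | COc1cc(O[Si](C(C)C)(C(C)C)C(C)C)cc([C@@H]2CC(=O)c3c(O)cccc3O2)c1 | intermediate
11 | (2S)-2-[3-methoxy-5-(triisopropylsilyloxy)phenyl]-5-[(4,4,5,5-tetramethyl-1,3,2-dioxaborolan-2-yl)oxy]chroman-4-one | COc1cc(O[Si](C(C)C)(C(C)C)C(C)C)cc([C@@H]2CC(=O)c3c(OB4OC(C)(C)C(C)(C)O4)cccc3O2)c1 | intermediate
12 | (2S)-2-[3-methoxy-5-(triisopropylsilyloxy)phenyl]-7-(4,4,5,5-tetramethyl-1,3,2-dioxaborolan-2-yl)-5-[(4,4,5,5-tetramethyl-1,3,2-dioxaborolan-2-yl)oxy]chroman-4-one | COc1cc(O[Si](C(C)C)(C(C)C)C(C)C)cc([C@@H]2CC(=O)c3c(OB4OC(C)(C)C(C)(C)O4)cc(B4OC(C)(C)C(C)(C)O4)cc3O2)c1 | intermediate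
13 | (2S)-5-hydroxy-2-[3-methoxy-5-(triisopropylsilyloxy)phenyl]-7-(4,4,5,5-tetramethyl-1,3,2-dioxaborolan-2-yl)chroman-4-one | COc1cc(O[Si](C(C)C)(C(C)C)C(C)C)cc([C@@H]2CC(=O)c3c(O)cc(B4OC(C)(C)C(C)(C)O4)cc3O2)c1 | intermediate
14 | (2S)-5,7-dihydroxy-2-[3-methoxy-5-(triisopropylsilyloxy)phenyl]chroman-4-one | COc1cc(O[Si](C(C)C)(C(C)C)C(C)C)cc([C@@H]2CC(=O)c3c(O)cc(O)cc3O2)c1 | intermediate
15 | (2S)-5-hydroxy-2-[3-methoxy-5-(triisopropylsilyloxy)phenyl]-7-(triisopropylsilyloxy)chroman-4-one | COc1cc(O[Si](C(C)C)(C(C)C)C(C)C)cc([C@@H]2CC(=O)c3c(O)cc(O[Si](C(C)C)(C(C)C)C(C)C)cc3O2)c1 | intermediate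
16 | 3-methylbut-2-en-1-ol | CC(C)=CCO | starting material
17 | (2S)-2-[3-methoxy-5-(triisopropylsilyloxy)phenyl]-5-(3-methylbut-2-enyloxy)-7-(triisopropylsilyloxy)chroman-4-one | COc1cc(O[Si](C(C)C)(C(C)C)C(C)C)cc([C@@H]2CC(=O)c3c(OCC=C(C)C)cc(O[Si](C(C)C)(C(C)C)C(C)C)cc3O2)c1 | intermediate
18 | (2S)-2-[3-methoxy-5-(triisopropylsilyloxy)phenyl]-6-(2-methylbut-3-en-2-yl)-7-(triisopropylsilyloxy)-2,3-dihydro-4H-chromene-4,5(6H)-dione (C6 epimers) | COc1cc(O[Si](C(C)C)(C(C)C)C(C)C)cc([C@@H]2CC(=O)C3=C(O2)C=C(O[Si](C(C)C)(C(C)C)C(C)C)C(C(C)(C)C=C)C3=O)c1 | intermediate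
19 | (2S)-2-[3-methoxy-5-(triisopropylsilyloxy)phenyl]-8-(3-methylbut-2-enyl)-7-(triisopropylsilyloxy)-2,3-dihydro-4H-chromene-4,5(8H)-dione (C8 epimers) | COc1cc(O[Si](C(C)C)(C(C)C)C(C)C)cc([C@@H]2CC(=O)C3=C(O2)C(CC=C(C)C)C(O[Si](C(C)C)(C(C)C)C(C)C)=CC3=O)c1 | intermediate
20 | (2S)-5-hydroxy-2-[3-methoxy-5-(triisopropylsilyloxy)phenyl]-8-(3-methylbut-2-enyl)-7-(triisopropylsilyloxy)chroman-4-one | COc1cc(O[Si](C(C)C)(C(C)C)C(C)C)cc([C@@H]2CC(=O)c3c(O)cc(O[Si](C(C)C)(C(C)C)C(C)C)c(CC=C(C)C)c3O2)c1 | intermediate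
21 | ethyl (2S)-2-[3-methoxy-5-(triisopropylsilyloxy)phenyl]-8-(3-methylbut-2-enyl)-4-oxo-7-(triisopropylsilyloxy)chroman-5-yl carbonate | COc1cc(O[Si](C(C)C)(C(C)C)C(C)C)cc([C@@H]2CC(=O)c3c(OC(=O)OCC)cc(O[Si](C(C)C)(C(C)C)C(C)C)c(CC=C(C)C)c3O2)c1 | intermediate
22 | (2S)-2-[3-methoxy-5-(triisopropylsilyloxy)phenyl]-8-(3-methylbut-2-enyl)-7-(triisopropylsilyloxy)-2,3-dihydro-5H-chromen-5-one | COc1cc(O[Si](C(C)C)(C(C)C)C(C)C)cc([C@@H]2CC=C3C(=O)C=C(O[Si](C(C)C)(C(C)C)C(C)C)C(CC=C(C)C)=C3O2)c1 | intermediate
23 | (2S)-2-[3-methoxy-5-(triisopropylsilyloxy)phenyl]-8-(3-methylbut-2-enyl)-7-(triisopropylsilyloxy)chroman-5-ol | COc1cc(O[Si](C(C)C)(C(C)C)C(C)C)cc([C@@H]2CCc3c(O)cc(O[Si](C(C)C)(C(C)C)C(C)C)c(CC=C(C)C)c3O2)c1 | intermediate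
24 | (2S)-2-(3-hydroxy-5-methoxyphenyl)-8-(3-methylbut-2-enyl)chromane-5,7-diol | COc1cc(O)cc([C@@H]2CCc3c(O)cc(O)c(CC=C(C)C)c3O2)c1 | target

## Step count and risks

Total steps: 12. Longest linear sequence: 11 steps (steps 1, 2 and 4–12 from compound 1); the aldehyde branch adds step 3.

**Step 4 (key step).** The enol silane is hindered, and its ring carbonyl and methoxy oxygen can bind titanium. Turnover may therefore stall, or the aldehyde may be attacked outside the chiral environment, so that facial selectivity is poor.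
Fallback: from ketone 2 and aldehyde 5, a reagent-controlled boron aldol replaces the catalytic enol silane addition. Ketone 2 is enolised at the acetyl group with B-chlorodiisopinocampheylborane (Ipc2BCl) and Et3N in Et2O at −78 °C, and 5 is added. Oxidative work-up (H2O2, pH 7 buffer, MeOH) releases hydroxy ketone 7, which CF3CO2H in CH2Cl2 closes as in step 4, so the route is rejoined at 8. The antipode of the borane is chosen to give the 3S carbinol. Such methyl ketone aldols are as a rule less selective than the catalytic reaction, so enrichment by crystallisation of 10 or 14 would be planned. This path isolates nothing outside the compound list (F0).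

**Step 5.** Site selectivity of the oxidation may be lost: enol silylation toward C3, or hydride abstraction by the quinone at the benzylic C2–H, would dehydrogenate ring C instead of ring A and destroy the stereocentre. Over-oxidation of the flavanone by excess quinone would have the same effect.
Fallback: from 8, a halogenation–dehydrohalogenation that relies only on acidity, with DBU (2.2 equiv) and BrCCl3 in CH2Cl2 at −20 °C. The amidine should remove only the doubly vinylogous C8 proton, since the C3 and C6 protons are far less acidic. The extended enolate is brominated to (2S)-8-bromo-2-[3-methoxy-5-(triisopropylsilyloxy)phenyl]-2,3,7,8-tetrahydro-4H-chromene-4,5(6H)-dione F1. The second equivalent of base eliminates HBr across C7–C8, and the dienone tautomerises, so the route is rejoined at 10.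

**Step 6.** The O-boryl group may direct part of the borylation to C6, and pinacolborane may hydroborate the boron-chelated C4 carbonyl.
Fallback: from 10, covalent protection replaces the transient O-boryl group. Acetylation (Ac2O, pyridine, DMAP cat., CH2Cl2, 0 °C) gives (2S)-2-[3-methoxy-5-(triisopropylsilyloxy)phenyl]-4-oxochroman-5-yl acetate F2. Borylation without pinacolborane pre-treatment ([Ir(OMe)(cod)]2, 4,4'-di-tert-butyl-2,2'-bipyridine, B2pin2, THF, 70 °C) gives the C7 boronate, (2S)-2-[3-methoxy-5-(triisopropylsilyloxy)phenyl]-4-oxo-7-(4,4,5,5-tetramethyl-1,3,2-dioxaborolan-2-yl)chroman-5-yl acetate F3; the acetoxy group shields C6 and no boron sits on the carbonyl. Oxone oxidation gives (2S)-7-hydroxy-2-[3-methoxy-5-(triisopropylsilyloxy)phenyl]-4-oxochroman-5-yl acetate F4. Mild deacetylation (NH4OAc, aqueous MeOH, rt) rejoins the route at 14.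

Further compounds
F0 | step 4 | none | none
F1 | step 5 | (2S)-8-bromo-2-[3-methoxy-5-(triisopropylsilyloxy)phenyl]-2,3,7,8-tetrahydro-4H-chromene-4,5(6H)-dione | COc1cc(O[Si](C(C)C)(C(C)C)C(C)C)cc([C@@H]2CC(=O)C3=C(O2)C(Br)CCC3=O)c1
F2 | step 6 | (2S)-2-[3-methoxy-5-(triisopropylsilyloxy)phenyl]-4-oxochroman-5-yl acetate | COc1cc(O[Si](C(C)C)(C(C)C)C(C)C)cc([C@@H]2CC(=O)c3c(OC(C)=O)cccc3O2)c1
F3 | step 6 | (2S)-2-[3-methoxy-5-(triisopropylsilyloxy)phenyl]-4-oxo-7-(4,4,5,5-tetramethyl-1,3,2-dioxaborolan-2-yl)chroman-5-yl acetate | COc1cc(O[Si](C(C)C)(C(C)C)C(C)C)cc([C@@H]2CC(=O)c3c(OC(C)=O)cc(B4OC(C)(C)C(C)(C)O4)cc3O2)c1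
F4 | step 6 | (2S)-7-hydroxy-2-[3-methoxy-5-(triisopropylsilyloxy)phenyl]-4-oxochroman-5-yl acetate | COc1cc(O[Si](C(C)C)(C(C)C)C(C)C)cc([C@@H]2CC(=O)c3c(OC(C)=O)cc(O)cc3O2)c1
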